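The trap is to read the amber run, with 15.6% target at 2.50 d, as a slow flask that wants heat. The red run reads 0.5% at 0.625 d and 16.7% at 1.67 d, so I take this as an induction, with by-product speeding its own making.

| setting | amber | violet | red | north-west | south |
|---|---|---|---|---|---|
| starting material | 0.50 M | 0.75 M | 1 M | 1.0 M | 1.0 M |
| reagent | 0.70 equiv | 0.70 equiv | 0.35 equiv | 0.700 equiv | 0.700 equiv |
| temperature | 30 °C | 42 °C | 30 °C | 35 °C | 50 °C |
| remark | run made earlier | run made earlier | run made earlier |  |  |
| time |  |  |  | 3.0 d | 3.0 d |

| run | time / d | target / % |
|---|---|---|
| amber | 0.208 | 0 |
| amber | 0.333 | 1.3 |
| amber | 0.625 | 1.2 |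
| amber | 1.25 | 3.6 |
| amber | 2.50 | 15.6 |
| violet | 0.500 | 27.0 |
| violet | 1.04 | 56.4 |
| violet | 1.25 | 60.7 |
| violet | 2.08 | 61.6 |
| violet | 2.50 | 61.5 |
| red | 0.208 | 0.6 |
| red | 0.625 | 0.5 |
| red | 1.04 | 6.4 |
| red | 1.67 | 16.7 |
| red | 2.50 | 27.3 |

(each reading ± 1 percentage point)

1. the best flask by amount of target, in percent of the starting material charged; "all alike" if 1.5 percentage points covers them all (north-west / south / all alike)
2. amount of target at the end, in percent of the starting material charged, north-west
3. amount of target at the end, in percent of the starting material charged, south

- candidate steps: starting material + reagent -> target + by-product; reagent + target -> over-reaction product; starting material + reagent + by-product -> target + 2 by-product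

I turn the settings one at a time. Time: the violet run reads 61.6% at 2.08 d and 61.5% at 2.50 d, so between those readings waiting gains nothing beyond the scatter there. Temperature: I expect heat to bring that stop earlier, and the red run, cooler than both new flasks, has already made 27.3% on 0.35 equiv of reagent, so I expect both flasks to finish within 3.0 d.

Reagent: at 0.700 equiv it is the limiting reagent of both new flasks. Each target costs one reagent, and each over-reaction product has cost two. I therefore read the violet plateau against its charge, and the shortfall in molar units is the reagent gap 0.0637 M.

Concentration: in the self-speeding step target is made in proportion to starting material, by-product and reagent, and it is used in proportion to target and reagent. Reagent cancels and by-product tracks target, so the ratio of making to using follows starting material and drifts down as that falls. At equal equivalents and equal temperature, then, I expect the gap to stay fixed in molar units. I carry it unchanged to both flasks, although neither stands at the violet temperature, which gives my own 63.6% target for both. The single violet plateau cannot show how temperature moves the gap.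

The forecast says all alike, with 63.5% for north-west and 63% for south: “The final yield then depends on selectivity”.

The flasks give all alike, with 62.8% for north-west and 63.8% for south.

    starting material + reagent → target + by-product (k = 1.50 × 10⁻⁴ M⁻¹ min⁻¹, Ea = 81.0 kJ mol⁻¹)
    reagent + target → over-reaction product (k = 0.00110 M⁻¹ min⁻¹, Ea = 68.0 kJ mol⁻¹)
    starting material + reagent + by-product → target + 2 by-product (k = 0.0370 M⁻² min⁻¹, Ea = 77.0 kJ mol⁻¹)
    (constants at 50 °C)

Against the 0.0637 M I carried, the gap is 0.0717 M in north-west and 0.0620 M in south. The neighbour is north-west with 2.80 equiv of reagent, where 35.4% of the reagent charge remains, so 1.81 equiv is spent. Starting material stands at 0%, so target and over-reaction product share the charge, and the same accounting puts over-reaction product at 0.810 equiv. That neighbour holds 80.8% over-reaction product and 19.2% target.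

The data were generated by integration with made-up constants, noise included.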